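At the very start the flask holds no dissolved gas; it has to cross in before free catalyst can turn substrate into target, and each crossing molecule can also kill a free catalyst.

substrate 0.20 M; gas phase 13 mM (held); free catalyst 0.2 mol%; time 30 min

    gas phase ⇌ dissolved gas, rate k1*(csat - [dissolved gas]) (k1 = 0.0149 s⁻¹, csat = 13 mM)
    substrate + dissolved gas + free catalyst → free catalyst + target (k2 = 58.1 L² mol⁻² s⁻¹)
    dissolved gas + free catalyst → spent catalyst (k3 = 0.0246 L mol⁻¹ s⁻¹)
    2 dissolved gas → self-condensation product (k4 = 0.0108 L mol⁻¹ s⁻¹)

- how much target there is at 30 min, in percent of the substrate charged
- the change that raises the amount of target at 30 min, in percent of the substrate charged most ("none" if none brings more than 2 percentage points) (ash / elm / cedar / none)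
- amount of target at 30 min, in percent of the substrate charged, after elm

- ash: doubling the saturation concentration of gas phase, all else as stated
- elm: doubling the amount of free catalyst, all else as stated
- cedar: doubling the transfer coefficient of step 1, all else as stated

- for a step with 2 of a species take k times the square, and two of it per event
- at the start none of the gas is dissolved
- run time (flask): 30 min

**Where does dissolved gas stand in this flask after the lag?** My reckoning: transfer removes gas from the deficit at 0.0149 s⁻¹, and the catalytic cycle takes it at 0.00465 s⁻¹, which is slower. The balance of these two, at the starting charges, gives 9.91 mM, approached with a time constant of 51.2 s, far shorter than the run.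

**How long does free catalyst last in this flask?** Its loss is pseudo-first-order at that level, with a half-life of 47.4 min. The run is 0.633 half-lives, which leaves 64.5 % free.

**But catalyst dwindles while it works, so what does a rate times a time mean?** Nothing; I divide instead. The catalytic step and the death step carry the same c(dissolved gas), so it cancels: the logarithmic fall of c(substrate) equals the reach times the fraction of catalyst lost. The reach is the catalytic constant over the death constant, times the starting c(free catalyst), here 0.945. With the catalyst lost by the asked time, this flask gives 28.5 %.

**And the changes?** Elm doubles the reach but lowers c(dissolved gas), giving 43.1 %. Narrowly, I choose elm.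

The forecast, on the ground “Catalyst death matters”, says 34.9 %, 53.3 % after elm, and ash. My figure for the flask is lower, and my choice differs.

The simulation gives 29.2 %, 46.3 % after elm, and elm as the best change, gaining 17 percentage points against 15 points for ash and 2.3 points for cedar. At 30.0 min in the flask, dissolved gas has a half-life of 5.5 min by the catalytic step and 31 h by the death step, a ratio of 335. The reach times the 36.5 % of catalyst spent is 0.345, and the logarithmic fall to 70.8 % substrate is 0.345.

In the neighbour flask charged with 0.34 M substrate, the reach is 1.61 and the balance at the starting charges puts dissolved gas at 6.84 mM, which gives 34.3 %. The simulation gives 37.5 %.

The rate constants are made up; the rest is arithmetic.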